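**Plan**

- Germacrane numbering is used: carbocycle C1–C10, lactone ring O–C12(=O)–C11–C7–C6, C13 methylene, C14/C15 methyls. The retrosynthesis cuts the O9–angeloyl ester, C11=C13 (phosphonate olefination), C2–C3 of the ten-membered ring (allyl sulfone alkylation), C4=C5 (Wittig), C7–C11 (carbenoid C–H insertion, which also opens the γ-lactone) and C1=C10 (cuprate addition to an ynoate).
- Forward: D-galactose supplies C5–C10. The Z C1=C10 allyl sulfone is built on a pyranoside and the chain is opened to a galactitol ester. The γ-lactone closes first (C–H insertion), the E C4=C5 allyl bromide is then grown from C5, and the carbocycle closes second (C2–C3). Methylenation, angeloylation and diol release follow.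
- Enabling feature: C6–C9 are four contiguous oxygenated carbons with the D-galacto pattern, and C7 differs from a sugar carbon only in carrying C11 where the sugar has hydrogen. The five-membered ring O–C12–C11–C7–C6 can therefore be made by inserting C11 of an ester on O6 into the C7–H bond.
- Stereochemistry: C6, C8 and C9 are C2, C4 and C5 of D-galactose and are never touched. C7 is galactose C3, substituted with retention. Z C1=C10 comes from syn carbocupration, E C4=C5 from a stabilised ylide, and the angelate geometry from angelic acid.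

Key step: step 17

Remark: galactose C1–C6 become germacrane C5–C10; in the octose names the two added carbons (germacrane C1, C2) are C7 and C8. Centres that are mixtures and never reach the target (anomeric carbon of 14, C11 of the phosphono lactones, C2 of sulfone 28) are left open in the SMILES.

**Route**

Step 1
Reactants: 1 D-galactose
Product: 2 allyl α-D-galactopyranoside
Conditions: allyl alcohol (solvent), Amberlite IR-120 (H+ form), 80 °C; crystallisation
Reagents that add atoms: allyl alcohol, C=CCO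
Why: Fischer glycosidation under thermodynamic control should favour the crystalline α-pyranoside; the anomeric centre only serves to keep O5 masked in the ring and is erased in step 11.

Step 2
Reactants: 2 allyl α-D-galactopyranoside
Product: 3 allyl 3,4-O-isopropylidene-6-O-(2-methoxypropan-2-yl)-α-D-galactopyranoside
Conditions: 2,2-dimethoxypropane (solvent), TsOH·H2O (cat.), rt; Et3N quench
Reagents that add atoms: 2,2-dimethoxypropane, COC(C)(C)OC
Why: Acid-catalysed transacetalisation closes the dioxolane on the cis-3,4-diol and traps the primary O6 as a mixed acetal, so that O2–H should remain the only free hydroxyl.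

Step 3
Reactants: 3 allyl 3,4-O-isopropylidene-6-O-(2-methoxypropan-2-yl)-α-D-galactopyranoside
Product: 5 allyl 3,4-O-isopropylidene-2-O-(4-methoxybenzyl)-α-D-galactopyranoside, via mixed acetal 4 (not isolated)
Conditions: NaH, 4-methoxybenzyl chloride, n-Bu4NI (cat.), DMF, 0 °C to rt; then PPTS (cat.), MeOH, 0 °C
Reagents that add atoms: 4-methoxybenzyl chloride, COc1ccc(CCl)cc1
Why: Williamson etherification of the single free hydroxyl, followed by methanolysis of the acyclic mixed acetal, which is far more labile than the cyclic acetonide, should free O6 alone.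

Step 4
Reactants: 5 allyl 3,4-O-isopropylidene-2-O-(4-methoxybenzyl)-α-D-galactopyranoside
Product: 6 allyl 3,4-O-isopropylidene-2-O-(4-methoxybenzyl)-α-D-galacto-hexodialdo-1,5-pyranoside
Conditions: PhI(OAc)2, TEMPO (cat.), CH2Cl2, rt
Reagents that add atoms: none
Why: Oxoammonium (TEMPO) oxidation takes the primary alcohol to the aldehyde without over-oxidation and without touching the PMB ether, the allyl group or the acetonide.

Step 5
Reactants: 6 allyl 3,4-O-isopropylidene-2-O-(4-methoxybenzyl)-α-D-galacto-hexodialdo-1,5-pyranoside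
Product: 7 allyl 6,7-dideoxy-3,4-O-isopropylidene-2-O-(4-methoxybenzyl)-α-D-galacto-hept-6-ynopyranoside
Conditions: dimethyl (1-diazo-2-oxopropyl)phosphonate, K2CO3, MeOH, 0 °C to rt
Reagents that add atoms: dimethyl (1-diazo-2-oxopropyl)phosphonate, CC(=O)C(=[N+]=[N-])P(=O)(OC)OC
Why: Seyferth–Gilbert homologation in its Ohira–Bestmann form converts the aldehyde into the terminal alkyne under conditions mild enough to leave the adjacent ring stereocentre (future C9) unchanged.

Step 6
Reactants: 7 allyl 6,7-dideoxy-3,4-O-isopropylidene-2-O-(4-methoxybenzyl)-α-D-galacto-hept-6-ynopyranoside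
Product: 8 methyl (allyl 6,7-dideoxy-3,4-O-isopropylidene-2-O-(4-methoxybenzyl)-α-D-galacto-oct-6-ynopyranosid)uronate
Conditions: n-BuLi, THF, −78 °C; then ClCO2Me, −78 to −20 °C
Reagents that add atoms: methyl chloroformate, COC(=O)Cl
Why: Acylation of the lithium acetylide with the chloroformate gives the ynoate, whose ester carbon becomes C2.

Step 7
Reactants: 8 methyl (allyl 6,7-dideoxy-3,4-O-isopropylidene-2-O-(4-methoxybenzyl)-α-D-galacto-oct-6-ynopyranosid)uronate
Product: 9 methyl (allyl 6,7-dideoxy-3,4-O-isopropylidene-2-O-(4-methoxybenzyl)-6-C-methyl-α-D-galacto-oct-6(Z)-enopyranosid)uronate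
Conditions: Me2CuLi (CuI, MeLi), THF, −78 °C; MeOH quench at −78 °C
Reagents that add atoms: lithium dimethylcuprate, [Li+].C[Cu-]C (from CuI and methyllithium, [Li]C)
Why: Conjugate addition of the Gilman cuprate to the ynoate is a syn carbocupration, and protonation of the alkenylcopper at −78 °C with retention should leave the sugar carbon (C9) and the ester cis, which is the Z geometry of C1=C10 with C14 in place.

Step 8
Reactants: 9 methyl (allyl 6,7-dideoxy-3,4-O-isopropylidene-2-O-(4-methoxybenzyl)-6-C-methyl-α-D-galacto-oct-6(Z)-enopyranosid)uronate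
Product: 10 allyl 6,7-dideoxy-3,4-O-isopropylidene-2-O-(4-methoxybenzyl)-6-C-methyl-α-D-galacto-oct-6(Z)-enopyranoside
Conditions: DIBAL-H, CH2Cl2, −78 °C; Rochelle salt work-up
Reagents that add atoms: none
Why: 1,2-Reduction of the enoate by the aluminium hydride gives the allylic alcohol (C2–OH) with the olefin geometry preserved.

Step 9
Reactants: 10 allyl 6,7-dideoxy-3,4-O-isopropylidene-2-O-(4-methoxybenzyl)-6-C-methyl-α-D-galacto-oct-6(Z)-enopyranoside
Product: 12 allyl 6,7,8-trideoxy-3,4-O-isopropylidene-2-O-(4-methoxybenzyl)-6-C-methyl-8-(phenylsulfonyl)-α-D-galacto-oct-6(Z)-enopyranoside, via mesylate 11 (not isolated)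
Conditions: MsCl, Et3N, CH2Cl2, −20 °C; then PhSO2Na, n-Bu4NI (cat.), DMF, rt
Reagents that add atoms: sodium benzenesulfinate, [Na+].[O-]S(=O)c1ccccc1; methanesulfonyl chloride, CS(=O)(=O)Cl (atoms stay in 11 only)
Why: The allylic mesylate is displaced at the primary carbon by the sulfinate sulfur (SN2, S-alkylation), which should keep the Z olefin and install the group that later turns C2 into a carbanion.

Step 10
Reactants: 12 allyl 6,7,8-trideoxy-3,4-O-isopropylidene-2-O-(4-methoxybenzyl)-6-C-methyl-8-(phenylsulfonyl)-α-D-galacto-oct-6(Z)-enopyranoside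
Product: 14 6,7,8-trideoxy-3,4-O-isopropylidene-2-O-(4-methoxybenzyl)-6-C-methyl-8-(phenylsulfonyl)-D-galacto-oct-6(Z)-enopyranose, via prop-1-enyl glycoside 13 (not isolated)
Conditions: [Ir(cod)(PMePh2)2]PF6 (cat., activated with H2), THF, rt; then I2, NaHCO3, THF/H2O, 0 °C
Reagents that add atoms: none
Why: Iridium hydride isomerisation of the allyl ether to the enol ether leaves the trisubstituted olefin alone, and iodine-assisted hydrolysis of the enol ether frees the hemiacetal without acid, so acetonide and PMB ether should survive.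

Step 11
Reactants: 14 6,7,8-trideoxy-3,4-O-isopropylidene-2-O-(4-methoxybenzyl)-6-C-methyl-8-(phenylsulfonyl)-D-galacto-oct-6(Z)-enopyranose
Product: 15 6,7,8-trideoxy-3,4-O-isopropylidene-2-O-(4-methoxybenzyl)-6-C-methyl-8-(phenylsulfonyl)-D-galacto-oct-6(Z)-enitol
Conditions: NaBH4, MeOH, 0 °C to rt
Reagents that add atoms: none
Why: Borohydride reduction of the open-chain aldehyde tautomer gives the alditol; because the C10 end is already elaborated, the two chain ends stay distinct and only O1 (on C5) and O5 (on C9) are free.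

Step 12
Reactants: 15 6,7,8-trideoxy-3,4-O-isopropylidene-2-O-(4-methoxybenzyl)-6-C-methyl-8-(phenylsulfonyl)-D-galacto-oct-6(Z)-enitol
Product: 16 1-O-(2,2,2-trichloroethoxycarbonyl) derivative of 15
Conditions: 2,2,2-trichloroethyl chloroformate, pyridine, CH2Cl2, −40 to −20 °C
Reagents that add atoms: 2,2,2-trichloroethyl chloroformate, ClC(=O)OCC(Cl)(Cl)Cl
Why: Acylation with the chloroformate at low temperature should pick the primary hydroxyl over the hindered allylic secondary one, and the carbonate both deactivates the C5–H bonds for step 17 and can be removed later without base.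

Step 13
Reactants: 16 1-O-(2,2,2-trichloroethoxycarbonyl) derivative of 15
Product: 17 5-O-(tert-butyldimethylsilyl)-1-O-(2,2,2-trichloroethoxycarbonyl) derivative of 15
Conditions: TBSOTf, 2,6-lutidine, CH2Cl2, −40 to 0 °C
Reagents that add atoms: tert-butyldimethylsilyl trifluoromethanesulfonate, CC(C)(C)[Si](C)(C)OS(=O)(=O)C(F)(F)F
Why: Silylation with the silyl triflate covers the remaining hindered hydroxyl (O9) with a group that lasts until step 25.

Step 14
Reactants: 17 5-O-(tert-butyldimethylsilyl)-1-O-(2,2,2-trichloroethoxycarbonyl) derivative of 15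
Product: 18 5-O-(tert-butyldimethylsilyl)-6,7,8-trideoxy-3,4-O-isopropylidene-6-C-methyl-8-(phenylsulfonyl)-1-O-(2,2,2-trichloroethoxycarbonyl)-D-galacto-oct-6(Z)-enitol
Conditions: DDQ, CH2Cl2/pH 7 buffer, 0 °C
Reagents that add atoms: none
Why: Oxidative cleavage of the electron-rich PMB ether by DDQ frees O2 (the future lactone oxygen on C6) without affecting the carbonate, silyl ether, acetonide or sulfone.

Step 15
Reactants: 18 5-O-(tert-butyldimethylsilyl)-6,7,8-trideoxy-3,4-O-isopropylidene-6-C-methyl-8-(phenylsulfonyl)-1-O-(2,2,2-trichloroethoxycarbonyl)-D-galacto-oct-6(Z)-enitol; 19 diethylphosphonoacetic acid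
Product: 20 2-O-[(diethoxyphosphoryl)acetyl] ester of 18
Conditions: DCC, DMAP (cat.), CH2Cl2, 0 °C to rt
Reagents that add atoms: none
Why: Steglich esterification of the only free hydroxyl attaches C11 and C12 to O6.

Step 16
Reactants: 20 2-O-[(diethoxyphosphoryl)acetyl] ester of 18
Product: 21 2-O-[diazo(diethoxyphosphoryl)acetyl] ester of 18
Conditions: 4-acetamidobenzenesulfonyl azide, DBU, MeCN, 0 °C
Reagents that add atoms: 4-acetamidobenzenesulfonyl azide, CC(=O)Nc1ccc(cc1)S(=O)(=O)N=[N+]=[N-]
Why: Regitz diazo transfer to the doubly activated methylene gives the stable diazo(phosphono)acetate; the amine base is too weak to deprotonate the allyl sulfone.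

Step 17
Reactants: 21 2-O-[diazo(diethoxyphosphoryl)acetyl] ester of 18
Product: 22 α-phosphono γ-lactone with quaternary C7 (C5 Troc carbonate)
Conditions: Rh2(OAc)4 (2 mol %), benzene, reflux, slow addition of 21 at high dilution
Reagents that add atoms: none
Why: Loss of N2 at Rh2(OAc)4 gives an electrophilic dirhodium carbenoid at C11, which inserts into the C7–H bond through a concerted three-centre transition state, forming C7–C11 and with it the O–C12–C11–C7–C6 γ-lactone. The closest known reaction type is the Rh2(OAc)4-catalysed intramolecular C–H insertion of diazo(phosphono)acetates into C–H bonds next to an ether oxygen, which gives α-phosphono γ-butyrolactones. The lactone closes in the 1,5 mode, the carbenoid carbon bonding to the carbon β to the ester oxygen through a five-membered transition state. The quaternary stereocentre C7 is controlled by the substrate alone, since insertion proceeds with retention and C11 takes the place of the hydrogen of galactose C3; the two C11 epimers converge in step 24. The step needs site selectivity for the C7 methine: the dioxolane oxygen on C7 makes this tertiary C–H bond hydridic, the carbonate on O5 deactivates the competing C5 methylene, insertion at C8–H would need a six-membered transition state, and cyclopropanation of the remote C1=C10 olefin would have to close an eight- or nine-membered ring.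

Step 18
Reactants: 22 α-phosphono γ-lactone with quaternary C7 (C5 Troc carbonate)
Product: 23 α-phosphono γ-lactone C5 alcohol
Conditions: Zn dust, AcOH/THF, rt
Reagents that add atoms: none
Why: Zinc reduces the trichloroethyl group, and β-elimination with loss of CO2 removes the carbonate under weakly acidic conditions that leave lactone, phosphonate, silyl ether, acetonide and sulfone intact.

Step 19
Reactants: 23 α-phosphono γ-lactone C5 alcohol
Product: 25 (4E)-enal (C3 aldehyde), via aldehyde 24 (not isolated)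
Conditions: Dess–Martin periodinane, CH2Cl2, 0 °C to rt; filtration; then Ph3P=C(CH3)CHO, toluene, 60 °C
Reagents that add atoms: 2-(triphenylphosphoranylidene)propanal, CC(C=O)=P(c1ccccc1)(c1ccccc1)c1ccccc1
Why: Dess–Martin oxidation gives the α-acyloxy aldehyde, used crude to avoid epimerisation at C6, and the Wittig reaction with the weakly basic stabilised ylide should give the E trisubstituted enal (C6 trans to C3) because oxaphosphetane formation is reversible.

Step 20
Reactants: 25 (4E)-enal (C3 aldehyde)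
Product: 26 (4E)-allylic alcohol (C3–OH)
Conditions: NaBH4, CeCl3·7H2O, MeOH, −40 °C
Reagents that add atoms: none
Why: Luche 1,2-reduction of the enal is much faster than any attack on the lactone, so only the aldehyde should be reduced.

Step 21
Reactants: 26 (4E)-allylic alcohol (C3–OH)
Product: 27 (4E)-allylic bromide (C3–Br)
Conditions: CBr4, PPh3, CH2Cl2, 0 °C
Reagents that add atoms: carbon tetrabromide, BrC(Br)(Br)Br
Why: The Appel reaction converts the primary allylic alcohol into the bromide under neutral conditions without allylic transposition.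

Step 22
Reactants: 27 (4E)-allylic bromide (C3–Br)
Product: 28 macrocyclic 2-phenylsulfonyl germacranolide phosphonate
Conditions: KHMDS (2.3 equiv), THF (0.002 M, slow addition of 27), −78 to −20 °C; AcOH quench
Reagents that add atoms: none
Why: The first equivalent of base turns the phosphono lactone into its potassium enolate, which shields the lactone carbonyl, and the second forms the sulfonyl-stabilised allyl anion, whose intramolecular SN2 alkylation at its α-carbon C2 by the C3 bromide (the allyl sulfone alkylation used for head-to-head 1,5-dienes and germacrane rings) closes the ten-membered ring with both olefin geometries retained.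

Step 23
Reactants: 28 macrocyclic 2-phenylsulfonyl germacranolide phosphonate
Product: 29 11-(diethoxyphosphoryl) germacranolide (9-OTBS, 7,8-acetonide)
Conditions: LiHMDS (1.1 equiv), THF, −78 °C; then PdCl2(dppp) (5 mol %), LiBHEt3, 0 °C; AcOH quench
Reagents that add atoms: none
Why: With C11 held as its lithium enolate, which protects the lactone from hydride and keeps the allylic C6–O bond from ionising, zerovalent palladium formed in situ ionises the allylic sulfone and hydride is delivered to the less substituted terminus C2 (palladium-catalysed reductive desulfonylation of allylic sulfones), which should leave Z C1=C10 in place.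

Step 24
Reactants: 29 11-(diethoxyphosphoryl) germacranolide (9-OTBS, 7,8-acetonide)
Product: 30 α-methylene lactone (9-OTBS, 7,8-acetonide)
Conditions: K2CO3, 37% aq. HCHO, THF, 0 °C to rt
Reagents that add atoms: formaldehyde, C=O
Why: Horner–Wadsworth–Emmons olefination of the phosphonate anion with formaldehyde installs C13, converges both C11 epimers, and should outrun β-elimination of the C7 oxygen because the anion is trapped as it forms.

Step 25
Reactants: 30 α-methylene lactone (9-OTBS, 7,8-acetonide)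
Product: 31 9-hydroxy α-methylene lactone 7,8-acetonide
Conditions: HF·pyridine, pyridine, THF, 0 °C to rt
Reagents that add atoms: none
Why: Buffered fluoride desilylation frees O9 alone, the acetonide still covering O7 and O8 and the medium being too weakly nucleophilic to add to the methylene lactone.

Step 26
Reactants: 31 9-hydroxy α-methylene lactone 7,8-acetonide; 32 angelic acid
Product: 34 9-O-angeloyl α-methylene lactone 7,8-acetonide, via mixed anhydride 33 (not isolated)
Conditions: 2,4,6-trichlorobenzoyl chloride, Et3N, toluene, rt; then 31, 75 °C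
Reagents that add atoms: 2,4,6-trichlorobenzoyl chloride, O=C(Cl)c1c(Cl)cc(Cl)cc1Cl (atoms stay in 33 only)
Why: Yamaguchi esterification through the mixed anhydride, run without a nucleophilic catalyst, should acylate the only free hydroxyl while keeping the Z geometry of the angeloyl group, which comes unchanged from angelic acid.

Step 27
Reactants: 34 9-O-angeloyl α-methylene lactone 7,8-acetonide
Product: 35 CNP0303917.1
Conditions: AcOH/H2O (4:1), 40 °C
Reagents that add atoms: none
Why: Acid-catalysed hydrolysis of the dioxolane frees the C7 and C8 hydroxyls; dilute acetic acid is chosen to limit transannular cyclisation of the 1(10),4-diene, angeloyl migration from O9 to O8 and isomerisation of the angelate.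

**Compound list**

1 | D-galactose | O=C[C@H](O)[C@@H](O)[C@@H](O)[C@H](O)CO | starting material
2 | allyl α-D-galactopyranoside | C=CCO[C@@H]1[C@H](O)[C@@H](O)[C@@H](O)[C@@H](CO)O1 | intermediate
3 | allyl 3,4-O-isopropylidene-6-O-(2-methoxypropan-2-yl)-α-D-galactopyranoside | C=CCO[C@@H]1[C@H](O)[C@H]2OC(C)(C)O[C@H]2[C@@H](COC(C)(C)OC)O1 | intermediate
4 | allyl 3,4-O-isopropylidene-2-O-(4-methoxybenzyl)-6-O-(2-methoxypropan-2-yl)-α-D-galactopyranoside (mixed acetal) | C=CCO[C@@H]1[C@H](OCc3ccc(OC)cc3)[C@H]2OC(C)(C)O[C@H]2[C@@H](COC(C)(C)OC)O1 | intermediate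
5 | allyl 3,4-O-isopropylidene-2-O-(4-methoxybenzyl)-α-D-galactopyranoside | C=CCO[C@@H]1[C@H](OCc3ccc(OC)cc3)[C@H]2OC(C)(C)O[C@H]2[C@@H](CO)O1 | intermediate
6 | allyl 3,4-O-isopropylidene-2-O-(4-methoxybenzyl)-α-D-galacto-hexodialdo-1,5-pyranoside (C6 aldehyde of 5) | C=CCO[C@@H]1[C@H](OCc3ccc(OC)cc3)[C@H]2OC(C)(C)O[C@H]2[C@@H](C=O)O1 | intermediate
7 | allyl 6,7-dideoxy-3,4-O-isopropylidene-2-O-(4-methoxybenzyl)-α-D-galacto-hept-6-ynopyranoside (terminal alkyne) | C=CCO[C@@H]1[C@H](OCc3ccc(OC)cc3)[C@H]2OC(C)(C)O[C@H]2[C@@H](C#C)O1 | intermediate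
8 | methyl (allyl 6,7-dideoxy-3,4-O-isopropylidene-2-O-(4-methoxybenzyl)-α-D-galacto-oct-6-ynopyranosid)uronate (ynoate) | C=CCO[C@@H]1[C@H](OCc3ccc(OC)cc3)[C@H]2OC(C)(C)O[C@H]2[C@@H](C#CC(=O)OC)O1 | intermediate
9 | methyl (allyl 6,7-dideoxy-3,4-O-isopropylidene-2-O-(4-methoxybenzyl)-6-C-methyl-α-D-galacto-oct-6(Z)-enopyranosid)uronate (sugar C5 and CO2Me cis) | C=CCO[C@@H]1[C@H](OCc3ccc(OC)cc3)[C@H]2OC(C)(C)O[C@H]2[C@@H](/C(C)=C\C(=O)OC)O1 | intermediate
10 | allyl 6,7-dideoxy-3,4-O-isopropylidene-2-O-(4-methoxybenzyl)-6-C-methyl-α-D-galacto-oct-6(Z)-enopyranoside (C8 allylic alcohol) | C=CCO[C@@H]1[C@H](OCc3ccc(OC)cc3)[C@H]2OC(C)(C)O[C@H]2[C@@H](/C(C)=C\CO)O1 | intermediate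
11 | 8-O-methanesulfonate of 10 | C=CCO[C@@H]1[C@H](OCc3ccc(OC)cc3)[C@H]2OC(C)(C)O[C@H]2[C@@H](/C(C)=C\COS(C)(=O)=O)O1 | intermediate
12 | allyl 6,7,8-trideoxy-3,4-O-isopropylidene-2-O-(4-methoxybenzyl)-6-C-methyl-8-(phenylsulfonyl)-α-D-galacto-oct-6(Z)-enopyranoside | C=CCO[C@@H]1[C@H](OCc3ccc(OC)cc3)[C@H]2OC(C)(C)O[C@H]2[C@@H](/C(C)=C\CS(=O)(=O)c4ccccc4)O1 | intermediate
13 | (E)-prop-1-enyl glycoside corresponding to 12 | C/C=C/O[C@@H]1[C@H](OCc3ccc(OC)cc3)[C@H]2OC(C)(C)O[C@H]2[C@@H](/C(C)=C\CS(=O)(=O)c4ccccc4)O1 | intermediate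
14 | 6,7,8-trideoxy-3,4-O-isopropylidene-2-O-(4-methoxybenzyl)-6-C-methyl-8-(phenylsulfonyl)-D-galacto-oct-6(Z)-enopyranose (anomeric mixture) | OC1[C@H](OCc3ccc(OC)cc3)[C@H]2OC(C)(C)O[C@H]2[C@@H](/C(C)=C\CS(=O)(=O)c4ccccc4)O1 | intermediate
15 | 6,7,8-trideoxy-3,4-O-isopropylidene-2-O-(4-methoxybenzyl)-6-C-methyl-8-(phenylsulfonyl)-D-galacto-oct-6(Z)-enitol (1,5-diol) | OC[C@H](OCc1ccc(OC)cc1)[C@H]2OC(C)(C)O[C@H]2[C@H](O)/C(C)=C\CS(=O)(=O)c3ccccc3 | intermediate
16 | 1-O-(2,2,2-trichloroethoxycarbonyl) derivative of 15 | ClC(Cl)(Cl)COC(=O)OC[C@H](OCc1ccc(OC)cc1)[C@H]2OC(C)(C)O[C@H]2[C@H](O)/C(C)=C\CS(=O)(=O)c3ccccc3 | intermediate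
17 | 5-O-(tert-butyldimethylsilyl)-1-O-(2,2,2-trichloroethoxycarbonyl) derivative of 15 | ClC(Cl)(Cl)COC(=O)OC[C@H](OCc1ccc(OC)cc1)[C@H]2OC(C)(C)O[C@H]2[C@H](O[Si](C)(C)C(C)(C)C)/C(C)=C\CS(=O)(=O)c3ccccc3 | intermediate
18 | 5-O-(tert-butyldimethylsilyl)-6,7,8-trideoxy-3,4-O-isopropylidene-6-C-methyl-8-(phenylsulfonyl)-1-O-(2,2,2-trichloroethoxycarbonyl)-D-galacto-oct-6(Z)-enitol (free 2-OH) | ClC(Cl)(Cl)COC(=O)OC[C@H](O)[C@H]2OC(C)(C)O[C@H]2[C@H](O[Si](C)(C)C(C)(C)C)/C(C)=C\CS(=O)(=O)c3ccccc3 | intermediate
19 | diethylphosphonoacetic acid | OC(=O)CP(=O)(OCC)OCC | starting material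
20 | 2-O-[(diethoxyphosphoryl)acetyl] ester of 18 | ClC(Cl)(Cl)COC(=O)OC[C@H](OC(=O)CP(=O)(OCC)OCC)[C@H]2OC(C)(C)O[C@H]2[C@H](O[Si](C)(C)C(C)(C)C)/C(C)=C\CS(=O)(=O)c3ccccc3 | intermediate
21 | 2-O-[diazo(diethoxyphosphoryl)acetyl] ester of 18 (diazo ester on O6, germacrane numbering) | ClC(Cl)(Cl)COC(=O)OC[C@H](OC(=O)C(=[N+]=[N-])P(=O)(OCC)OCC)[C@H]2OC(C)(C)O[C@H]2[C@H](O[Si](C)(C)C(C)(C)C)/C(C)=C\CS(=O)(=O)c3ccccc3 | intermediate
22 | α-phosphono γ-lactone with quaternary C7: lactone O6–C12(=O)–C11[P(O)(OEt)2]–C7; C5 is CH2O-Troc, O7/O8 isopropylidene, O9 TBS, (Z)-C1=C10 with C14 methyl, C2 phenylsulfonyl; C11 epimers | ClC(Cl)(Cl)COC(=O)OC[C@@H]1OC(=O)C(P(=O)(OCC)OCC)[C@@]12OC(C)(C)O[C@H]2[C@H](O[Si](C)(C)C(C)(C)C)/C(C)=C\CS(=O)(=O)c3ccccc3 | intermediate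
23 | α-phosphono γ-lactone C5 alcohol (22 without the Troc group) | OC[C@@H]1OC(=O)C(P(=O)(OCC)OCC)[C@@]12OC(C)(C)O[C@H]2[C@H](O[Si](C)(C)C(C)(C)C)/C(C)=C\CS(=O)(=O)c3ccccc3 | intermediate
24 | C5 aldehyde of 23 | O=C[C@@H]1OC(=O)C(P(=O)(OCC)OCC)[C@@]12OC(C)(C)O[C@H]2[C@H](O[Si](C)(C)C(C)(C)C)/C(C)=C\CS(=O)(=O)c3ccccc3 | intermediate
25 | (4E)-enal: C6–C5H=C4(CH3)–C3HO on the phosphono lactone of 23 | O=C/C(C)=C/[C@@H]1OC(=O)C(P(=O)(OCC)OCC)[C@@]12OC(C)(C)O[C@H]2[C@H](O[Si](C)(C)C(C)(C)C)/C(C)=C\CS(=O)(=O)c3ccccc3 | intermediate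
26 | (4E)-allylic alcohol (C3–OH) from 25 | OC/C(C)=C/[C@@H]1OC(=O)C(P(=O)(OCC)OCC)[C@@]12OC(C)(C)O[C@H]2[C@H](O[Si](C)(C)C(C)(C)C)/C(C)=C\CS(=O)(=O)c3ccccc3 | intermediate
27 | (4E)-allylic bromide (C3–Br) from 26 | BrC/C(C)=C/[C@@H]1OC(=O)C(P(=O)(OCC)OCC)[C@@]12OC(C)(C)O[C@H]2[C@H](O[Si](C)(C)C(C)(C)C)/C(C)=C\CS(=O)(=O)c3ccccc3 | intermediate
28 | macrocyclic (1(10)Z,4E)-germacradien-6,12-olide with 2-phenylsulfonyl, 11-diethoxyphosphoryl, 7,8-O-isopropylidene and 9-O-TBS groups (C2 and C11 mixtures) | CCOP(=O)(OCC)C1C(=O)O[C@H]2/C=C(\C)CC(S(=O)(=O)c4ccccc4)/C=C(/C)[C@@H](O[Si](C)(C)C(C)(C)C)[C@@H]3OC(C)(C)O[C@]123 | intermediate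
29 | 11-(diethoxyphosphoryl)-(1(10)Z,4E)-germacradien-6,12-olide, 7,8-O-isopropylidene, 9-O-TBS (C11 epimers) | CCOP(=O)(OCC)C1C(=O)O[C@H]2/C=C(\C)CC/C=C(/C)[C@@H](O[Si](C)(C)C(C)(C)C)[C@@H]3OC(C)(C)O[C@]123 | intermediate
30 | (1(10)Z,4E)-germacra-1(10),4,11(13)-trien-6,12-olide, 7,8-O-isopropylidene, 9-O-TBS | C=C1C(=O)O[C@H]2/C=C(\C)CC/C=C(/C)[C@@H](O[Si](C)(C)C(C)(C)C)[C@@H]3OC(C)(C)O[C@]123 | intermediate
31 | 9-hydroxy-7,8-O-isopropylidene-(1(10)Z,4E)-germacra-1(10),4,11(13)-trien-6,12-olide | C=C1C(=O)O[C@H]2/C=C(\C)CC/C=C(/C)[C@@H](O)[C@@H]3OC(C)(C)O[C@]123 | intermediate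
32 | angelic acid, (Z)-2-methylbut-2-enoic acid | C/C=C(/C)C(=O)O | starting material
33 | angelic 2,4,6-trichlorobenzoic mixed anhydride | C/C=C(/C)C(=O)OC(=O)c1c(Cl)cc(Cl)cc1Cl | intermediate
34 | 9-O-angeloyl-7,8-O-isopropylidene-(1(10)Z,4E)-germacra-1(10),4,11(13)-trien-6,12-olide | C=C1C(=O)O[C@H]2/C=C(\C)CC/C=C(/C)[C@@H](OC(=O)/C(C)=C\C)[C@@H]3OC(C)(C)O[C@]123 | intermediate
35 | CNP0303917.1, 9-O-angeloyl-7,8-dihydroxy-(1(10)Z,4E)-germacra-1(10),4,11(13)-trien-6,12-olide | C=C1C(=O)O[C@H]2/C=C(\C)CC/C=C(/C)[C@@H](OC(=O)/C(C)=C\C)[C@H](O)[C@@]12O | target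

**Step count and risks**

Total step count: 27. Longest linear sequence: 27 steps (1 to 35); all other inputs are commercial reagents.

Steps most likely to fail:

1. Step 22 (ring closure). The C11 enolate may expel the C7 oxygen by β-elimination while it waits, or intermolecular alkylation may outrun closure of the strained ten-membered ring. Fallback, setting out from 26 and coming back at 30: the carbanion at C11 is avoided altogether by methylenating before ring closure and masking the methylene lactone.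
   - Alcohol 26 is olefinated with K2CO3 and aqueous formaldehyde to the α-methylene lactone alcohol F1.
   - Conjugate addition of benzeneselenol (PhSeSePh, NaBH4, EtOH) masks the exocyclic olefin as the 13-phenylselanyl lactone F2.
   - CBr4/PPh3 gives the allylic bromide F3.
   - One equivalent of LiHMDS at high dilution now forms only the sulfonyl carbanion, and alkylation gives the macrocyclic sulfone selenide F4.
   - Sodium amalgam (Na2HPO4, MeOH/THF, −20 °C) removes the sulfonyl group to give the macrocyclic selenide F5.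
   - H2O2/pyridine oxidises it to the selenoxide F6, whose syn elimination at room temperature restores the exocyclic methylene of 30.

2. Step 23 (desulfonylation). Hydride may be delivered at C10 instead of C2, or the allylpalladium intermediate may equilibrate, so that the double bond shifts or Z C1=C10 is lost. Fallback, setting out from 28 and coming back at 29: the C–S bond is cleaved by single-electron transfer instead of by palladium and hydride. SmI2 in THF/DMPU with MeOH at −78 °C reduces the neutral lactone 28 directly, with no enolate and no allylpalladium species, and protonation at the less hindered C2 gives 29. This fallback makes no new compound (F0).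

3. Step 26 (angeloylation). Acylation of the hindered allylic C9 hydroxyl may be slow enough for the activated angelate to isomerise to the tiglate, or for the 1,5-diene to rearrange thermally at 75 °C. Fallback, setting out from 31 and coming back at 34: the Z olefin of the ester is built after the acyl group is in place. Alcohol 31 is esterified (DCC, DMAP, 0 °C) with 2-[bis(2,2,2-trifluoroethoxy)phosphoryl]propanoic acid to the phosphonopropanoate F7, and Still–Gennari olefination (KHMDS, 18-crown-6, THF, −78 °C, acetaldehyde) converts it into the Z-2-methylbut-2-enoate 34.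

**Further compounds**

F1 | step 22 | α-methylene lactone (4E)-allylic alcohol (26 after methylenation; sulfone, TBS and acetonide unchanged) | OC/C(C)=C/[C@@H]1OC(=O)C(=C)[C@@]12OC(C)(C)O[C@H]2[C@H](O[Si](C)(C)C(C)(C)C)/C(C)=C\CS(=O)(=O)c3ccccc3
F2 | step 22 | 13-phenylselanyl lactone (benzeneselenol adduct of F1, C11 epimers) | OC/C(C)=C/[C@@H]1OC(=O)C(C[Se]c4ccccc4)[C@@]12OC(C)(C)O[C@H]2[C@H](O[Si](C)(C)C(C)(C)C)/C(C)=C\CS(=O)(=O)c3ccccc3
F3 | step 22 | allylic bromide (C3–Br) of F2 | BrC/C(C)=C/[C@@H]1OC(=O)C(C[Se]c4ccccc4)[C@@]12OC(C)(C)O[C@H]2[C@H](O[Si](C)(C)C(C)(C)C)/C(C)=C\CS(=O)(=O)c3ccccc3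
F4 | step 22 | macrocyclic sulfone selenide (2-phenylsulfonyl, 13-phenylselanyl, 7,8-O-isopropylidene, 9-O-TBS germacradienolide) | c5ccccc5[Se]CC1C(=O)O[C@H]2/C=C(\C)CC(S(=O)(=O)c4ccccc4)/C=C(/C)[C@@H](O[Si](C)(C)C(C)(C)C)[C@@H]3OC(C)(C)O[C@]123
F5 | step 22 | macrocyclic selenide (F4 without the sulfonyl group) | c5ccccc5[Se]CC1C(=O)O[C@H]2/C=C(\C)CC/C=C(/C)[C@@H](O[Si](C)(C)C(C)(C)C)[C@@H]3OC(C)(C)O[C@]123
F6 | step 22 | selenoxide of F5 | O=[Se](c5ccccc5)CC1C(=O)O[C@H]2/C=C(\C)CC/C=C(/C)[C@@H](O[Si](C)(C)C(C)(C)C)[C@@H]3OC(C)(C)O[C@]123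
F0 | step 23 | none | none
F7 | step 26 | 9-O-{2-[bis(2,2,2-trifluoroethoxy)phosphoryl]propanoyl} ester of 31 | C=C1C(=O)O[C@H]2/C=C(\C)CC/C=C(/C)[C@@H](OC(=O)C(C)P(=O)(OCC(F)(F)F)OCC(F)(F)F)[C@@H]3OC(C)(C)O[C@]123
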